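**Retrosynthetic overview**

1. The target is a (2S,2''S)-biflavanone. The upper flavanone has benzo ring A, pyranone ring C and aryl ring B (locants 2 to 8a and 1' to 6'). The lower flavanone has benzo ring D, pyranone ring F and aryl ring E (locants 2'' to 8a'' and 1''' to 6'''). The last step is hydrogenolysis of three benzyl ethers (5-OH, 5''-OH, 4'''-OH).
2. Two bonds are disconnected in one flask: the C3'–C6'' biaryl bond (slow-release Suzuki–Miyaura coupling of a MIDA boronate) and the C2–C1' bond of the upper flavanone (rhodium-catalysed asymmetric 1,4-addition to a chromone). Three components are joined: an achiral 5-benzyloxy-7-methoxychromone, a 1,3-diborylated anisole linchpin and the lower 6''-iodoflavanone.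
3. Enabling feature: ring B is a 1,3-hub. C1' carries C2 of ring C and C3' (ortho to the 4'-OMe) carries C6'' of ring D. Both halves contain the same (2S)-2-aryl-5-hydroxy-7-methoxychroman-4-one bicycle, so one chromone serves twice. C6'' is the only free carbon ortho to the chelated 5''-OH, which makes its iodination regioselective.
4. The lower flavanone comes from the same chromone by C6 iodination, O-benzylation and a first rhodium-catalysed asymmetric 1,4-addition of 4-(benzyloxy)phenylboronic acid.
5. Ring order: no ring is built. Bicycles A/C and D/F come preformed from 5,7-dihydroxychromone and rings B and E from arylboronic acids. The C2=C3 bond of ring F is saturated first (step 5), that of ring C in the key step.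

Key step: step 9

**Assumptions**

- The (S)-configured ligand (S)-MeO-F12-BIPHEP, (S)-6,6'-dimethoxy-2,2'-bis[bis(3,4,5-trifluorophenyl)phosphino]-1,1'-biphenyl, is assumed to give the (2S)-flavanone, by analogy with (S)-BINAP and cyclohexenone. If the sense is opposite, the (R)-ligand is used in steps 5 and 9.
- The tri-ortho-substituted biaryl axis is taken as freely rotating at room temperature, since the target carries no axial descriptor.

**Route**

Step 1
Reactants: 1 5,7-dihydroxy-4H-chromen-4-one
Product: 2 5-hydroxy-7-methoxy-4H-chromen-4-one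
Conditions: MeI, K2CO3, acetone, reflux
Reagents that add atoms: iodomethane, CI
Why: Williamson O-methylation should take place only at the free, more acidic 7-OH, because the 5-OH is held in a hydrogen bond to the C4 carbonyl.

Step 2
Reactants: 2 5-hydroxy-7-methoxy-4H-chromen-4-one
Product: 3 5-(benzyloxy)-7-methoxy-4H-chromen-4-one
Conditions: BnBr, K2CO3, DMF, 70 °C
Reagents that add atoms: benzyl bromide, BrCc1ccccc1
Why: Forcing Williamson etherification in DMF should break the chelate and cap the peri 5-OH before the rhodium chemistry.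

Step 3
Reactants: 2 5-hydroxy-7-methoxy-4H-chromen-4-one
Product: 4 5-hydroxy-6-iodo-7-methoxy-4H-chromen-4-one
Conditions: BnMe3N·ICl2, CaCO3, CH2Cl2/MeOH, rt
Reagents that add atoms: benzyltrimethylammonium dichloroiodate, C[N+](C)(C)Cc1ccccc1.Cl[I-]Cl
Why: Electrophilic aromatic iodination should occur at C6, the only free carbon ortho to the chelated 5-OH and flanked by the 7-OMe, as is usual for 5-hydroxy-7-alkoxy chromones and flavones with this reagent.

Step 4
Reactants: 4 5-hydroxy-6-iodo-7-methoxy-4H-chromen-4-one
Product: 5 5-(benzyloxy)-6-iodo-7-methoxy-4H-chromen-4-one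
Conditions: BnBr, K2CO3, DMF, 70 °C
Reagents that add atoms: benzyl bromide, BrCc1ccccc1
Why: Williamson O-benzylation of the chelated phenol should proceed under forcing conditions and installs the same protecting group as on the other phenols.

Step 5
Reactants: 5 5-(benzyloxy)-6-iodo-7-methoxy-4H-chromen-4-one; 6 [4-(benzyloxy)phenyl]boronic acid
Product: 7 (2S)-5-(benzyloxy)-2-[4-(benzyloxy)phenyl]-6-iodo-7-methoxychroman-4-one
Conditions: [Rh(OH)((S)-MeO-F12-BIPHEP)]2 (cat.), dioxane/H2O, 40 °C
Reagents that add atoms: none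
Why: In this rhodium-catalysed asymmetric 1,4-addition of an arylboronic acid to a chromone (Hayashi–Miyaura type), the aryl–rhodium species should add across C2=C3 on the face set by the chiral bisphosphine, giving C2'' as S, while the hindered, electron-rich C6–I bond should not react with monovalent rhodium at this temperature.

Step 6
Reactants: 8 (5-bromo-2-methoxyphenyl)boronic acid
Product: 9 2-(5-bromo-2-methoxyphenyl)-6-methyl-1,3,6,2-dioxazaborocane-4,8-dione
Conditions: MIDA, toluene/DMSO, Dean–Stark, reflux
Reagents that add atoms: N-methyliminodiacetic acid, CN(CC(=O)O)CC(=O)O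
Why: Dehydrative complexation should give the sp3-hybridised MIDA boronate, which masks the future C3' nucleophile against transmetalation.

Step 7
Reactants: 9 2-(5-bromo-2-methoxyphenyl)-6-methyl-1,3,6,2-dioxazaborocane-4,8-dione
Product: 10 2-[2-methoxy-5-(4,4,5,5-tetramethyl-1,3,2-dioxaborolan-2-yl)phenyl]-6-methyl-1,3,6,2-dioxazaborocane-4,8-dione
Conditions: B2pin2, PdCl2(dppf) (cat.), KOAc, dioxane, 85 °C
Reagents that add atoms: bis(pinacolato)diboron, CC1(C)OB(OC1(C)C)B1OC(C)(C)C(C)(C)O1
Why: Miyaura borylation of the aryl bromide under anhydrous KOAc conditions should leave the MIDA boronate untouched.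

Step 8
Reactants: 10 2-[2-methoxy-5-(4,4,5,5-tetramethyl-1,3,2-dioxaborolan-2-yl)phenyl]-6-methyl-1,3,6,2-dioxazaborocane-4,8-dione
Product: 11 [4-methoxy-3-(6-methyl-4,8-dioxo-1,3,6,2-dioxazaborocan-2-yl)phenyl]boronic acid
Conditions: NaIO4, NH4OAc, acetone/H2O, rt
Reagents that add atoms: water, O
Why: Periodate cleavage of the pinacol unit under buffered neutral conditions should free the boronic acid, while the MIDA boronate is stable to neutral water.

Step 9
Reactants: 3 5-(benzyloxy)-7-methoxy-4H-chromen-4-one; 11 [4-methoxy-3-(6-methyl-4,8-dioxo-1,3,6,2-dioxazaborocan-2-yl)phenyl]boronic acid; 7 (2S)-5-(benzyloxy)-2-[4-(benzyloxy)phenyl]-6-iodo-7-methoxychroman-4-one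
Product: 14 (2S)-5-(benzyloxy)-2-{3-[(2S)-5-(benzyloxy)-2-[4-(benzyloxy)phenyl]-7-methoxy-4-oxochroman-6-yl]-4-methoxyphenyl}-7-methoxychroman-4-one, via MIDA-boronate flavanone 12 (not isolated), via boronic acid flavanone 13 (not isolated)
Conditions: [Rh(OH)((S)-MeO-F12-BIPHEP)]2 (cat.), dioxane/H2O, 40 °C; then 7, Pd(OAc)2 (cat.), SPhos, K3PO4 (aq.), 45 °C, same flask
Reagents that add atoms: none
Why: Stage one is a rhodium-catalysed asymmetric 1,4-addition (Hayashi–Miyaura type) in which only the sp2 boronic acid of 11 transmetalates to the rhodium hydroxide, the aryl–rhodium species adds across C2=C3 of 3 and the oxa-π-allyl rhodium is protonated by water to give 12, the sp3 MIDA boronate being inert without base. The new C2 stereocentre is set S by catalyst control (enantiofacial carbometalation in the pocket of the chiral bisphosphine) and does not depend on the remote C2'' centre of 7, which enters only afterwards. Stage two is a slow-release Suzuki–Miyaura coupling, in which aqueous K3PO4 opens the MIDA cage to boronic acid 13, zerovalent palladium inserts into the C6''–I bond of 7, and transmetalation followed by reductive elimination forms the C3'–C6'' biaryl bond. No ring is closed; three components are joined around ring B with two C–C bonds and one stereocentre formed in one operation. The step needs chemoselection between the two boron atoms (secured by their sp2 and sp3 hybridisation), a ligand able to build a tri-ortho-substituted biaryl (SPhos) and retention of both C2 configurations (mild base, moderate temperature, every phenol capped so that no phenoxide assists ring opening). Iodide 7 is the limiting component and 3 is used in only slight excess over 11, so that no free boronic acid of 11 remains to couple through C1'.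

Step 10
Reactants: 14 (2S)-5-(benzyloxy)-2-{3-[(2S)-5-(benzyloxy)-2-[4-(benzyloxy)phenyl]-7-methoxy-4-oxochroman-6-yl]-4-methoxyphenyl}-7-methoxychroman-4-one
Product: 15 (2S)-5-hydroxy-2-{3-[(2S)-5-hydroxy-2-(4-hydroxyphenyl)-7-methoxy-4-oxochroman-6-yl]-4-methoxyphenyl}-7-methoxychroman-4-one
Conditions: H2 (1 atm), Pd/C, EtOAc/MeOH, rt
Reagents that add atoms: none
Why: Catalytic hydrogenolysis of the three aryl benzyl ethers under neutral conditions should release the two chelated 5-OH groups and the 4'''-OH without acid or base, so neither C2 centre should epimerise and the three methyl ethers stay in place.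

**Compound list**

1 | 5,7-dihydroxy-4H-chromen-4-one | O=c1ccoc2cc(O)cc(O)c12 | starting material
2 | 5-hydroxy-7-methoxy-4H-chromen-4-one | COc1cc(O)c2c(c1)occc2=O | intermediate
3 | 5-(benzyloxy)-7-methoxy-4H-chromen-4-one | COc1cc(OCc3ccccc3)c2c(c1)occc2=O | intermediate
4 | 5-hydroxy-6-iodo-7-methoxy-4H-chromen-4-one | COc1cc2occc(=O)c2c(O)c1I | intermediate
5 | 5-(benzyloxy)-6-iodo-7-methoxy-4H-chromen-4-one | COc1cc2occc(=O)c2c(OCc3ccccc3)c1I | intermediate
6 | [4-(benzyloxy)phenyl]boronic acid | OB(O)c1ccc(OCc2ccccc2)cc1 | starting material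
7 | (2S)-5-(benzyloxy)-2-[4-(benzyloxy)phenyl]-6-iodo-7-methoxychroman-4-one | COc1cc2c(c(OCc3ccccc3)c1I)C(=O)C[C@@H](c1ccc(OCc3ccccc3)cc1)O2 | intermediate
8 | (5-bromo-2-methoxyphenyl)boronic acid | COc1ccc(Br)cc1B(O)O | starting material
9 | 2-(5-bromo-2-methoxyphenyl)-6-methyl-1,3,6,2-dioxazaborocane-4,8-dione | COc1ccc(Br)cc1[B-]12OC(=O)C[N+]1(C)CC(=O)O2 | intermediate
10 | 2-[2-methoxy-5-(4,4,5,5-tetramethyl-1,3,2-dioxaborolan-2-yl)phenyl]-6-methyl-1,3,6,2-dioxazaborocane-4,8-dione | COc1ccc(B2OC(C)(C)C(C)(C)O2)cc1[B-]34OC(=O)C[N+]3(C)CC(=O)O4 | intermediate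
11 | [4-methoxy-3-(6-methyl-4,8-dioxo-1,3,6,2-dioxazaborocan-2-yl)phenyl]boronic acid | COc1ccc(B(O)O)cc1[B-]12OC(=O)C[N+]1(C)CC(=O)O2 | intermediate
12 | (2S)-5-(benzyloxy)-7-methoxy-2-[4-methoxy-3-(6-methyl-4,8-dioxo-1,3,6,2-dioxazaborocan-2-yl)phenyl]chroman-4-one | COc1cc(OCc3ccccc3)c2c(c1)O[C@H](c1ccc(OC)c([B-]34OC(=O)C[N+]3(C)CC(=O)O4)c1)CC2=O | intermediate
13 | {5-[(2S)-5-(benzyloxy)-7-methoxy-4-oxochroman-2-yl]-2-methoxyphenyl}boronic acid | COc1cc(OCc3ccccc3)c2c(c1)O[C@H](c1ccc(OC)c(B(O)O)c1)CC2=O | intermediate
14 | (2S)-5-(benzyloxy)-2-{3-[(2S)-5-(benzyloxy)-2-[4-(benzyloxy)phenyl]-7-methoxy-4-oxochroman-6-yl]-4-methoxyphenyl}-7-methoxychroman-4-one | COc1cc(OCc5ccccc5)c2c(c1)O[C@H](c1ccc(OC)c(-c3c(OC)cc4c(c3OCc5ccccc5)C(=O)C[C@@H](c3ccc(OCc5ccccc5)cc3)O4)c1)CC2=O | intermediate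
15 | (2S)-5-hydroxy-2-{3-[(2S)-5-hydroxy-2-(4-hydroxyphenyl)-7-methoxy-4-oxochroman-6-yl]-4-methoxyphenyl}-7-methoxychroman-4-one | COc1cc(O)c2c(c1)O[C@H](c1ccc(OC)c(-c3c(OC)cc4c(c3O)C(=O)C[C@@H](c3ccc(O)cc3)O4)c1)CC2=O | target

**Summary**

Total step count: 10. Longest linear sequence: 6 steps (steps 1, 3, 4, 5, 9, 10).

**Steps most likely to fail**

Step 9. Three processes threaten it. The aqueous phosphate stage may open ring C or ring F by base-induced retro-oxa-Michael reaction and so epimerise C2 or C2''. Residual rhodium may add unmasked 13 to leftover 3. Protodeboronation may outrun the hindered coupling. The fallback gives up the one-pot union for a stepwise, water-free fragment coupling; it sets out from 3 (7 is used unchanged) and returns at 14. Chromone 3 and commercial (3-bromo-4-methoxyphenyl)boronic acid (COc1ccc(B(O)O)cc1Br), under the rhodium conditions of step 5, should give (2S)-5-(benzyloxy)-2-(3-bromo-4-methoxyphenyl)-7-methoxychroman-4-one F1. Miyaura borylation (B2pin2, PdCl2(dppf), KOAc, dioxane, 80 °C) should convert it into (2S)-5-(benzyloxy)-7-methoxy-2-[4-methoxy-3-(4,4,5,5-tetramethyl-1,3,2-dioxaborolan-2-yl)phenyl]chroman-4-one F2. The isolated boronate is then coupled with 7 under anhydrous Suzuki–Miyaura conditions (Pd(OAc)2, SPhos, CsF, dioxane, 70 °C) to give 14 without hydroxide present.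

Step 5. Oxidative addition of the C6–I bond to the aryl–rhodium species, or hydrodeiodination, may compete with a conjugate addition that is slow on the doubly flanked, electron-rich chromone. The fallback sets the stereocentre before iodine is introduced; it sets out from 3 and 6 and returns at 7.
- Rhodium-catalysed asymmetric 1,4-addition of 6 to 3 (conditions of step 5) should give (2S)-5-(benzyloxy)-2-[4-(benzyloxy)phenyl]-7-methoxychroman-4-one F3.
- Chelation-controlled cleavage of the peri benzyl ether (MgBr2·OEt2, toluene, 60 °C) should give (2S)-2-[4-(benzyloxy)phenyl]-5-hydroxy-7-methoxychroman-4-one F4.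
- Iodination directed by the free 5-OH (BnMe3N·ICl2, CaCO3, CH2Cl2/MeOH, rt) should give (2S)-2-[4-(benzyloxy)phenyl]-5-hydroxy-6-iodo-7-methoxychroman-4-one F5.
- Non-basic Purdie-type benzylation (BnBr, Ag2O, CH2Cl2, rt), chosen to avoid base-induced ring opening of the 5-hydroxyflavanone, should return 7.

Step 10. Hydrogenolysis of the benzylic C2–O1 and C2''–O1'' bonds, or reduction of the aryl ketones, may compete with removal of the hindered peri benzyl ethers. The fallback replaces reductive cleavage by Lewis-acid benzyl transfer to an arene scavenger (BCl3, pentamethylbenzene, CH2Cl2, −78 °C). It sets out from 14 and returns at 15; the ordinary 7-, 7''- and 4'-methyl ethers should survive at this temperature. This fallback makes no new compound (entry F0).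

Further compounds
F1 | step 9 | (2S)-5-(benzyloxy)-2-(3-bromo-4-methoxyphenyl)-7-methoxychroman-4-one | COc1cc(OCc3ccccc3)c2c(c1)O[C@H](c1ccc(OC)c(Br)c1)CC2=O
F2 | step 9 | (2S)-5-(benzyloxy)-7-methoxy-2-[4-methoxy-3-(4,4,5,5-tetramethyl-1,3,2-dioxaborolan-2-yl)phenyl]chroman-4-one | COc1cc(OCc3ccccc3)c2c(c1)O[C@H](c1ccc(OC)c(B3OC(C)(C)C(C)(C)O3)c1)CC2=O
F3 | step 5 | (2S)-5-(benzyloxy)-2-[4-(benzyloxy)phenyl]-7-methoxychroman-4-one | COc1cc(OCc3ccccc3)c2c(c1)O[C@H](c1ccc(OCc3ccccc3)cc1)CC2=O
F4 | step 5 | (2S)-2-[4-(benzyloxy)phenyl]-5-hydroxy-7-methoxychroman-4-one | COc1cc(O)c2c(c1)O[C@H](c1ccc(OCc3ccccc3)cc1)CC2=O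
F5 | step 5 | (2S)-2-[4-(benzyloxy)phenyl]-5-hydroxy-6-iodo-7-methoxychroman-4-one | COc1cc2c(c(O)c1I)C(=O)C[C@@H](c1ccc(OCc3ccccc3)cc1)O2
F0 | step 10 | none | none
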